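The plan rests on detaching the dihydropyranone ring D from the hexasubstituted benzene ring C at its two aryl bonds, O1–C8a and C4–C4a. These sit on adjacent ring-C carbons, one polarised for a nucleophile and one for an acyl electrophile, which is the signature of an aryne. A symmetrical 4,5-methylenedioxybenzyne, released from a commercial silylaryl triflate, should take up 3-methylbut-2-enoic acid by O-addition, acyl shift and oxa-Michael closure, giving the 2,2-dimethylchromanone in one operation. The new ketone then directs C5 methylation, C8 is oxygenated, and the unmasked 6,7-catechol is annulated by a 2-fluoro-3-formylbenzoate active ester (ring A) to close the dioxepinone ring B.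

Key step: step 1

Remark: the target has no stereocentre. Rings C and D carry chromanone numbering (O1, C2, C3, C4, C4a, C5 to C8, C8a) and ring A carries primed benzoate numbering. Compound 1 is taken to be a catalogue aryne precursor.

Step 1
Reactants: 1 6-(trimethylsilyl)-1,3-benzodioxol-5-yl trifluoromethanesulfonate; 2 3-methylbut-2-enoic acid
Product: 5 6,7-methylenedioxy-2,2-dimethylchroman-4-one, via aryne 3 (not isolated), via hydroxyaryl enone 4 (not isolated)
Conditions: CsF, THF (dilute), 125 °C, sealed tube
Reagents that add atoms: none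
Why: Fluoride-induced 1,2-elimination of Me3SiF and triflate from 1 gives aryne 3, cesium 3-methylbut-2-enoate adds to it through oxygen (aryl C8a–O1 bond), and the ortho aryl anion so formed attacks its own ester carbonyl through a strained four-membered alkoxide that collapses by C–O cleavage (aryl C4a–C4 bond), an anionic Fries-type acyl shift that leaves the phenoxide of 4. Ring D then closes by 6-endo-trig oxa-Michael addition of that phenoxide to the β,β-dimethyl enone, which also sets the quaternary C2. The closest known reaction type is the formal insertion of arynes into the C–O bond of carboxylic acids, which with β-substituted acrylic acids is known to run on to 4-chromanones. No stereocentre is formed. Regioselectivity is made unnecessary by the substrate, because the two aryne carbons of 3 are related by symmetry; a C8 alkoxy group already in place would polarise the aryne so that oxygen adds to the far carbon, which is why C5 and C8 are filled afterwards. The chemoselectivity needed is acyl shift over protonation of the aryl anion (plain O-arylation), and hot dilute THF with sparingly soluble CsF should secure it by keeping free acid scarce.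

Step 2
Reactants: 5 6,7-methylenedioxy-2,2-dimethylchroman-4-one
Product: 6 6,7-methylenedioxy-2,2,5-trimethylchroman-4-one
Conditions: [Cp*Co(C6H6)](PF6)2 (cat.), trimethylboroxine, Ag2CO3, 1,2-dichloroethane/HFIP, 80 °C
Reagents that add atoms: trimethylboroxine CB1OB(C)OB(C)O1
Why: Ketone-directed C–H methylation (cobalt catalyst, boroxine as methyl source, silver salt as oxidant): C5–H is the only C–H ortho to the C4 carbonyl, so five-membered cyclometalation can occur at one site only, and the tied-back dioxole oxygen beside it is small enough to allow it.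

Step 3
Reactants: 6 6,7-methylenedioxy-2,2,5-trimethylchroman-4-one
Product: 7 8-iodo-6,7-methylenedioxy-2,2,5-trimethylchroman-4-one
Conditions: NIS, TFA (cat.), MeCN, 0 °C to rt, dark
Reagents that add atoms: N-iodosuccinimide O=C1CCC(=O)N1I
Why: Electrophilic aromatic iodination: C8–H is the only aromatic hydrogen left, is ortho to O1 and O7 and meta to the acyl group, so ring iodination should outrun α-iodination of the ketone.

Step 4
Reactants: 7 8-iodo-6,7-methylenedioxy-2,2,5-trimethylchroman-4-one
Product: 8 8-methoxy-6,7-methylenedioxy-2,2,5-trimethylchroman-4-one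
Conditions: CuI (cat.), 3,4,7,8-tetramethyl-1,10-phenanthroline, Cs2CO3, MeOH/toluene, 110 °C, sealed tube
Reagents that add atoms: methanol CO
Why: Ullmann-type copper-catalysed C–O coupling of an aryl iodide with an aliphatic alcohol; both flanking oxygens are tied back in rings, which keeps the C8–I bond accessible, and any base-induced retro-oxa-Michael opening of ring D is reversible.

Step 5
Reactants: 8 8-methoxy-6,7-methylenedioxy-2,2,5-trimethylchroman-4-one
Product: 9 6,7-dihydroxy-8-methoxy-2,2,5-trimethylchroman-4-one
Conditions: BCl3, CH2Cl2, −78 to 0 °C; then H2O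
Reagents that add atoms: none
Why: Lewis-acid cleavage of an aryl methylenedioxy acetal, a known reaction that is faster than cleavage of aryl methyl ethers because chloride opens the boron-activated O–CH2–O unit to a chloromethyl ether that hydrolyses on work-up.

Step 6
Reactants: 10 2,6-difluoro-4-methylbenzaldehyde
Product: 11 2-fluoro-6-methoxy-4-methylbenzaldehyde
Conditions: NaOMe (1.0 equiv), MeOH, 0 °C to rt
Reagents that add atoms: sodium methoxide C[O-].[Na+]
Why: Nucleophilic aromatic substitution (SNAr) ortho to the formyl group; the two fluorines are equivalent, and the first methoxy group deactivates the ring toward a second substitution.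

Step 7
Reactants: 11 2-fluoro-6-methoxy-4-methylbenzaldehyde
Product: 12 2-fluoro-3-iodo-6-methoxy-4-methylbenzaldehyde
Conditions: NIS, TFA, MeCN, rt to 50 °C, dark
Reagents that add atoms: N-iodosuccinimide O=C1CCC(=O)N1I
Why: Electrophilic aromatic iodination para to the methoxy group: C3 is para to OMe, ortho to CH3, meta to CHO and flanked by the small fluorine, whereas C5 is squeezed between OMe and CH3.

Step 8
Reactants: 12 2-fluoro-3-iodo-6-methoxy-4-methylbenzaldehyde
Product: 13 2,4,6-trichlorophenyl 2-fluoro-3-formyl-4-methoxy-6-methylbenzoate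
Conditions: 2,4,6-trichlorophenyl formate, Pd(OAc)2 (cat.), Xantphos, Et3N, toluene, rt
Reagents that add atoms: 2,4,6-trichlorophenyl formate O=COc1c(Cl)cc(Cl)cc1Cl
Why: Palladium-catalysed aryloxycarbonylation of an aryl iodide in which the formate, decomposed by the amine, supplies both CO and the phenol; oxidative addition of the C–I bond proceeds at room temperature, where the aldehyde and the C–F bond stay untouched.

Step 9
Reactants: 9 6,7-dihydroxy-8-methoxy-2,2,5-trimethylchroman-4-one; 13 2,4,6-trichlorophenyl 2-fluoro-3-formyl-4-methoxy-6-methylbenzoate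
Product: 15 di-O-methyl depsidone (target with OMe at C4' and C8), via depside 14 (not isolated)
Conditions: Et3N, DMAP (cat.), THF, rt; then Cs2CO3, DMF (dilute), 50 °C
Reagents that add atoms: none
Why: Active-ester acyl transfer followed by intramolecular SNAr (seven-membered closure of ring B): under base the acyl group of the catechol monoester should rest on the more basic O6, while the para-acyl-stabilised O7 phenoxide, the dominant anion, displaces the fluoride that is activated by the ortho formyl and ortho ester groups.

Step 10
Reactants: 15 di-O-methyl depsidone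
Product: 16 target CNP0271978.0
Conditions: BBr3, CH2Cl2, −78 to 0 °C; then H2O
Reagents that add atoms: none
Why: Boron tribromide cleavage of aryl methyl ethers: the C4' ether is chelation-activated by the formyl group and the twisted C8 ether between two oxygens is Lewis basic, while the aryl ester, the aldehyde and the vinylogous-ester-type O1–C2 bond should survive at low temperature.

Compound list
1 | 6-(trimethylsilyl)-1,3-benzodioxol-5-yl trifluoromethanesulfonate | C[Si](C)(C)c1cc2OCOc2cc1OS(=O)(=O)C(F)(F)F | starting material
2 | 3-methylbut-2-enoic acid | CC(C)=CC(=O)O | starting material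
3 | 5,6-didehydro-1,3-benzodioxole (4,5-methylenedioxybenzyne) | C1OC2=CC#CC=C2O1 | intermediate
4 | 1-(6-hydroxy-1,3-benzodioxol-5-yl)-3-methylbut-2-en-1-one (present as its cesium phenoxide) | CC(C)=CC(=O)c1cc2OCOc2cc1O | intermediate
5 | 6,7-methylenedioxy-2,2-dimethylchroman-4-one | CC1(C)CC(=O)c2cc3OCOc3cc2O1 | intermediate
6 | 6,7-methylenedioxy-2,2,5-trimethylchroman-4-one | CC1(C)CC(=O)c2c(C)c3OCOc3cc2O1 | intermediate
7 | 8-iodo-6,7-methylenedioxy-2,2,5-trimethylchroman-4-one | CC1(C)CC(=O)c2c(C)c3OCOc3c(I)c2O1 | intermediate
8 | 8-methoxy-6,7-methylenedioxy-2,2,5-trimethylchroman-4-one | CC1(C)CC(=O)c2c(C)c3OCOc3c(OC)c2O1 | intermediate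
9 | 6,7-dihydroxy-8-methoxy-2,2,5-trimethylchroman-4-one | CC1(C)CC(=O)c2c(C)c(O)c(O)c(OC)c2O1 | intermediate
10 | 2,6-difluoro-4-methylbenzaldehyde | Cc1cc(F)c(C=O)c(F)c1 | starting material
11 | 2-fluoro-6-methoxy-4-methylbenzaldehyde | COc1cc(C)cc(F)c1C=O | intermediate
12 | 2-fluoro-3-iodo-6-methoxy-4-methylbenzaldehyde | COc1cc(C)c(I)c(F)c1C=O | intermediate
13 | 2,4,6-trichlorophenyl 2-fluoro-3-formyl-4-methoxy-6-methylbenzoate | COc1cc(C)c(C(=O)Oc2c(Cl)cc(Cl)cc2Cl)c(F)c1C=O | intermediate
14 | 7-hydroxy-8-methoxy-2,2,5-trimethyl-4-oxochroman-6-yl 2-fluoro-3-formyl-4-methoxy-6-methylbenzoate (depside) | COc1cc(C)c(C(=O)Oc2c(C)c3C(=O)CC(C)(C)Oc3c(OC)c2O)c(F)c1C=O | intermediate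
15 | di-O-methyl depsidone (target with OMe at C4' of ring A and at C8 of ring C) | Cc1cc(OC)c(C=O)c2c1C(=O)Oc1c(C)c3c(c(OC)c1O2)OC(C)(C)CC3=O | intermediate
16 | CNP0271978.0 | Cc1cc(O)c(C=O)c2c1C(=O)Oc1c(C)c3c(c(O)c1O2)OC(C)(C)CC3=O | target

Total step count: 10. Longest linear sequence: 7 (steps 1 to 5, 9 and 10).

Steps most likely to fail

Step 9. Three processes may interfere:
- acyl migration between O6 and O7, followed by closure through the more nucleophilic O6 phenoxide;
- aryl O-to-O migration, if substitution precedes acylation;
- intermolecular substitution that leads to oligomers.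

The fallback makes the ether first with O6 masked and closes the lactone without a free neighbouring phenoxide. It sets out from 9 and 12 and returns at 15. Alkylation of the monoanion of 9 (BnBr, one equivalent of K2CO3, DMF) should give 7-benzyloxy-6-hydroxy-8-methoxy-2,2,5-trimethylchroman-4-one F1. MOMCl and iPr2NEt should then give its 6-O-methoxymethyl ether F2, and hydrogenolysis (H2, Pd/C, EtOAc) should free O7 to give 7-hydroxy-8-methoxy-6-(methoxymethoxy)-2,2,5-trimethylchroman-4-one F3. Intermolecular SNAr on iodide 12 (K2CO3, DMSO, 100 °C) should give the 6-O-methoxymethyl diaryl ether iodide F4. Aqueous HCl in THF should remove the acetal to give the 6-hydroxy diaryl ether iodide F5. Palladium-catalysed carbonylative lactonisation (Pd(OAc)2, Xantphos, CO 1 atm, Et3N, toluene, 80 °C) should close ring B to 15.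

Step 2. Cyclometalation at C5–H, wedged between the carbonyl-bearing C4a and the dioxole oxygen, may be too slow, so that the catalyst decays before turnover. The fallback replaces C–H activation by halogenation and cross-coupling. It sets out from 5 and returns at 8. Iodination of 5 (NIS, TFA cat., MeCN) should go to the more activated C8 and give 8-iodo-6,7-methylenedioxy-2,2-dimethylchroman-4-one F6. Copper-catalysed methoxylation as in step 4 should give 8-methoxy-6,7-methylenedioxy-2,2-dimethylchroman-4-one F7. NBS in MeCN should fill the last free position, para to the new methoxy group, to give 5-bromo-8-methoxy-6,7-methylenedioxy-2,2-dimethylchroman-4-one F8. Suzuki–Miyaura methylation (trimethylboroxine, Pd(dppf)Cl2, K2CO3, dioxane/H2O, 90 °C) should give 8.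

Step 1. The aryl anion may be protonated before the acyl shift, which leaves plain O-arylation, or the electron-rich aryne may be consumed unproductively at high temperature. The fallback keeps the idea of forming both aryl bonds at once but uses a (3+2) cycloaddition instead of nucleophilic insertion. It sets out from 1 and returns at 5. CsF in MeCN at rt acts on 1 and on commercial N-hydroxyacetimidoyl chloride and releases aryne 3 and acetonitrile oxide together. Their cycloaddition should give 3-methyl-5,6-methylenedioxy-1,2-benzisoxazole F9. N–O hydrogenolysis (H2, Pd/C) followed by aqueous HCl should give 1-(6-hydroxy-1,3-benzodioxol-5-yl)ethanone F10. Kabbe condensation with acetone (pyrrolidine, MeOH, reflux) should give 5.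

Further compounds
F1 | step 9 | 7-benzyloxy-6-hydroxy-8-methoxy-2,2,5-trimethylchroman-4-one | CC1(C)CC(=O)c2c(C)c(O)c(OCc3ccccc3)c(OC)c2O1
F2 | step 9 | 7-benzyloxy-8-methoxy-6-(methoxymethoxy)-2,2,5-trimethylchroman-4-one | CC1(C)CC(=O)c2c(C)c(OCOC)c(OCc3ccccc3)c(OC)c2O1
F3 | step 9 | 7-hydroxy-8-methoxy-6-(methoxymethoxy)-2,2,5-trimethylchroman-4-one | CC1(C)CC(=O)c2c(C)c(OCOC)c(O)c(OC)c2O1
F4 | step 9 | 3-iodo-6-methoxy-2-{[8-methoxy-6-(methoxymethoxy)-2,2,5-trimethyl-4-oxochroman-7-yl]oxy}-4-methylbenzaldehyde | COCOc1c(C)c2C(=O)CC(C)(C)Oc2c(OC)c1Oc1c(I)c(C)cc(OC)c1C=O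
F5 | step 9 | 2-[(6-hydroxy-8-methoxy-2,2,5-trimethyl-4-oxochroman-7-yl)oxy]-3-iodo-6-methoxy-4-methylbenzaldehyde | Oc1c(C)c2C(=O)CC(C)(C)Oc2c(OC)c1Oc1c(I)c(C)cc(OC)c1C=O
F6 | step 2 | 8-iodo-6,7-methylenedioxy-2,2-dimethylchroman-4-one | CC1(C)CC(=O)c2cc3OCOc3c(I)c2O1
F7 | step 2 | 8-methoxy-6,7-methylenedioxy-2,2-dimethylchroman-4-one | CC1(C)CC(=O)c2cc3OCOc3c(OC)c2O1
F8 | step 2 | 5-bromo-8-methoxy-6,7-methylenedioxy-2,2-dimethylchroman-4-one | CC1(C)CC(=O)c2c(Br)c3OCOc3c(OC)c2O1
F9 | step 1 | 3-methyl-5,6-methylenedioxy-1,2-benzisoxazole | Cc1noc2cc3OCOc3cc12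
F10 | step 1 | 1-(6-hydroxy-1,3-benzodioxol-5-yl)ethanone | CC(=O)c1cc2OCOc2cc1O
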